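- In a one-step world, solid substrate → target, every percent of solid lost is target, so the red flask at 180 min should hold 78.1% target; it reads 29.0%.

| setting | red | blue | flask |
|---|---|---|---|
| solid substrate | 0.063 M | 0.063 M | 0.063 M |
| temperature | 100 °C | 95 °C | 100 °C |
| remark | the very flask that is asked about, followed so far | run made earlier |  |
| time |  |  | 6.0 h |

- red (time / min: target / %, solid substrate / %): 25.0: 5.8, 88.3; 40.0: 8.8, 81.7; 60.0: 14.0, 74.5; 120: 22.1, 46.8; 180: 29.0, 21.9; 300: 32.2, 0
- blue (time / min: target / %, solid substrate / %): 25.0: 7.7, 88.6; 40.0: 10.0, 82.0; 60.0: 14.3, 72.7; 120: 25.2, 47.8; 180: 33.7, 21.2; 300: 35.8, 0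

(readings scatter by 0.5 percentage points)

- solid substrate is a solid; its amount is given per volume of the solution
- target taken out counts as made
- at the start none of the solid substrate is in solution

- north-east: at 6.0 h take out 90% of the target then present, then wait 2.0 h
- west: change nothing and wait 2.0 h more
- south-east: at 6.0 h raise the temperature by 20 K, then wait 2.0 h

1. target, in percent of the solid substrate first charged, at 6.0 h
2. what to do for the largest gain in target; "none" if nothing gains more than 2 percentage points (north-east / west / south-east / none)
3. target present, with what was taken out counted in, in percent of the solid substrate first charged, after west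
4. target present, with what was taken out counted in, in percent of the solid substrate first charged, after south-east

- Main step first: the red solid loses 0.248 mM min⁻¹ between 25.0 min and 60.0 min, and 0.261 mM min⁻¹ between 120 min and 180 min, so the rate does not follow the amount of solid.
- That reads as pseudo-zero-order dissolution, with the rate tied to a dissolved concentration that stays low rather than to the solid. The feed rate r_d, the charge in mM times the percent of solid lost per minute, is 0.270 mM min⁻¹ in the red run.
- The blue run gives 0.274 mM min⁻¹, about the same as red.
- So the line for the red solid reaches zero at t_e = 233 min, shorter than the 6.0 h asked about, and the red solid reads 0% at 300 min.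
- One more process: target per solid lost reads 54.9% at 60.0 min but 37.1% at 180 min, so dissolved material also goes elsewhere, increasingly with time.
- The rest: red target gains 3.2 percentage points from 180 min to 300 min, where its last reading is 32.2%, while the last reading of the cooler blue run is 35.8%. A single last reading shows no plateau, but the red reading, lower than the blue one, may point to a balance among dissolved species.
- My own reckoning for the red flask at 6.0 h takes over that last reading, 32.2% with its scatter of 0.5 points, and expects little from waiting. If the balance is real, taking out target lets it refill, so north-east.
- The forecast gives 31.5%, north-east, 31% after west and 20.5% after south-east, holding that “equilibrium favours target less when hot”.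
- The simulated flask gives 31.1%; north-east gains 18 points, and the totals are 30.4% after west and 33.6% after south-east. At 180 min starting material stands at 4.53 mM, less than the saturation value 34 mM. The line r_d puts the solid at 84.6% at 36.0 min, and this flask holds 83.5%.

    starting material ⇌ third isomer (K = 2.60, k = 0.00630 min⁻¹, Ea = 125 kJ mol⁻¹, ΔH = −48.0 kJ mol⁻¹)
    starting material ⇌ target (K = 4.80, k = 0.300 min⁻¹, Ea = 111 kJ mol⁻¹, ΔH = −28.0 kJ mol⁻¹)
    starting material ⇌ isomer of the product A (K = 2.90, k = 0.0510 min⁻¹, Ea = 116 kJ mol⁻¹, ΔH = −18.0 kJ mol⁻¹)
    target ⇌ isomer of the product B (K = 1.10, k = 0.0120 min⁻¹, Ea = 124 kJ mol⁻¹, ΔH = −43.0 kJ mol⁻¹)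
    solid substrate ⇌ starting material, rate k5*(cs5 - [starting material]) while solid is left; crystals form when [starting material] > cs5 (solubility = 34.0 mM, k = 0.00880 min⁻¹)
    (constants at 100 °C)

- Second flask, the neighbour with 0.25 M charged: at the same r_d, 6.0 h consumes 97.2 mM, leaving 61.1% of its own charge as solid.
- Computed, that neighbour holds 62.5% solid and 13.0% target.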